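Cuts, in retrosynthetic order: C16–C4′ (diene to butenolide), C12–C13 (decalin arm to dienol), the C8=C9 alkene of ring B, and C9–C10 at the quaternary carbon.
Enabling feature: ring B holds a tetrasubstituted C8=C9 alkene, with a methyl group on C8 and the side chain on C9 next to quaternary C10. Read backwards, C8 is the carbonyl carbon of a methyl ketone and C9 the inner carbon of an alkyne, both attached to ring A.
Forward, rings: ring A comes intact from α-ionone, the C10 alkyne is added by radical hydroalkynylation, and ring B closes by alkyne–ketone metathesis through an oxetene, leaving an acetyl group (C11, C12) on C9.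
Forward, chain: the acetyl oxygen leaves via the enol triflate to give a vinyl group. Hydroboration and B-alkyl Suzuki coupling then join C12 to C13, and a Heck reaction adds the butenolide.
Stereochemistry: C5 comes from resolved (S)-α-ionone and C10 from capture of the C10 radical anti to the C5 side chain. The 13E alkene comes from a (Z)-vinyl iodide coupled with retention, and the 15E alkene from syn insertion and syn elimination in the Heck step.

Key step: step 6

Assumption: enantiopure α-ionone is not taken as a catalogue item, so the cheap racemate is resolved; positions are numbered as in drimanes and labdanes (ring A = C1–C5 and C10, ring B = C5–C10, chain C11–C16, C4′ = butenolide carbon bonded to C16).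

Step 1
Reactants: 1 (±)-α-ionone
Product: 2 (S)-(−)-α-ionone
Conditions: preparative SFC, cellulose tris(3,5-dimethylphenylcarbamate) phase, CO2/i-PrOH, UV detection; levorotatory enantiomer collected
Reagents that add atoms: none
Why: Chromatographic resolution of a racemate on a chiral stationary phase: the enone chromophore allows UV-triggered collection and the neutral conditions cannot move the ring alkene, so the single stereocentre, the future C5, is obtained in the S configuration.

Step 2
Reactants: 2 (S)-(−)-α-ionone
Product: 3 (S)-dihydro-α-ionone, 4-[(1S)-2,6,6-trimethylcyclohex-2-en-1-yl]butan-2-one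
Conditions: H2 (4 atm), RhCl(PPh3)3 (5 mol %), benzene–EtOH, 40 °C
Reagents that add atoms: none
Why: Homogeneous hydrogenation with RhCl(PPh3)3 selects by alkene substitution, so the disubstituted enone alkene should be saturated while the hindered trisubstituted ring alkene is neither reduced nor shifted and the allylic stereocentre stays intact.

Step 3
Reactants: 3 (S)-dihydro-α-ionone
Product: 4 2-methyl-2-{2-[(1S)-2,6,6-trimethylcyclohex-2-en-1-yl]ethyl}-1,3-dioxolane
Conditions: ethylene glycol, PPTS (10 mol %), benzene, reflux, Dean–Stark
Reagents that add atoms: ethylene glycol, OCCO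
Why: Acid-catalysed ketalisation with azeotropic removal of water masks the C8 ketone, which would otherwise intercept the C10 radical of step 4 by cyclisation and the methyllithium of step 5 by addition, and the weak acid PPTS should not isomerise the ring alkene.

Step 4
Reactants: 4 dihydro-α-ionone ethylene ketal; 5 p-tolyl 2-(trimethylsilyl)ethynyl sulfone
Product: 6 2-methyl-2-{2-[(1S,2S)-2,6,6-trimethyl-2-[(trimethylsilyl)ethynyl]cyclohexyl]ethyl}-1,3-dioxolane (alkynyl group trans to the side chain)
Conditions: Fe(acac)3 (30 mol %), PhSiH3 (2.5 equiv), 5 (2 equiv), EtOH, 60 °C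
Reagents that add atoms: none
Why: Markovnikov radical hydroalkynylation by metal-hydride hydrogen-atom transfer: the iron hydride made from Fe(acac)3 and PhSiH3 delivers H to C1, the tertiary C10 radical adds to the sulfonyl-bearing alkyne carbon of 5 (the silyl group steers it there) and the sulfonyl radical is expelled, and C10 should be set by equatorial capture in the chair with an equatorial side chain, which is anti to that chain and away from the axial C4 methyl group.

Step 5
Reactants: 6 silyl alkyne ketal
Product: 9 4-[(1S,2S)-2,6,6-trimethyl-2-(prop-1-yn-1-yl)cyclohexyl]butan-2-one (ring-A alkynyl methyl ketone), via lithium acetylide 7 (not isolated), via propynyl ketal 8 (not isolated)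
Conditions: MeLi·LiBr, THF, 0 °C to rt; MeI, 0 °C to rt; then 2 M aq HCl, rt
Reagents that add atoms: methyl iodide, CI; water, O
Why: Methyllithium attacks silicon and releases the lithium acetylide 7 (desilylative metalation), SN2 methylation with MeI supplies C12 and the acidic quench hydrolyses the dioxolane, none of which touches C5 or C10; a plain methyl cap is chosen for the alkyne so that the later enone bears no β-leaving group that acid could eliminate towards a divinyl ketone.

Step 6
Reactants: 9 ring-A alkynyl methyl ketone
Product: 11 1-[(4aS,8aS)-2,5,5,8a-tetramethyl-3,4,4a,5,6,7,8,8a-octahydronaphthalen-1-yl]ethan-1-one (bicyclic enone with the ketone at C11), via oxetene 10 (not isolated)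
Conditions: AuCl3 (5 mol %), AgSbF6 (15 mol %), dry toluene, 100 °C
Reagents that add atoms: none
Why: The cationic gold Lewis acid formed from AuCl3 and AgSbF6 polarises the C8 carbonyl group, the alkyne carbon C9 that sits on quaternary C10 attacks C8, and the linear vinyl cation that develops at C11, supported by its methyl substituent, is trapped by the former carbonyl oxygen to give the ring-fused oxetene 10. Relief of four-ring strain then drives a 4π electrocyclic opening of 10 in which C8–O breaks, so that C8=C9 and the C11 ketone appear together and the net change is a formal [2+2]/retro-[2+2] exchange. The closest known reaction type is the gold- or strong-acid-catalysed intramolecular alkyne–ketone metathesis of alkynyl ketones, which furnishes five- and six-membered cyclic enones with a tetrasubstituted alkene. Ring B closes in a 6-exo-dig mode at the alkyne, which is at the same time 6-exo-trig at the carbonyl group. No lasting stereocentre is made, since C8 of 10 becomes planar again, and C5 and C10 cannot epimerise because neither is enolisable. The step needs exo rather than seven-ring endo attack and metathesis rather than enol cyclisation or hydration: the four-atom tether C10–C5–C6–C7 with its trans-diequatorial arms brings C9 next to C8, the methyl-capped internal alkyne puts the positive charge on C11, and the dry medium and a substrate that holds only hydrocarbon, alkyne and ketone leave no acid-labile site.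

Step 7
Reactants: 11 bicyclic C11 enone
Product: 12 1-[(4aS,8aS)-2,5,5,8a-tetramethyl-3,4,4a,5,6,7,8,8a-octahydronaphthalen-1-yl]ethenyl trifluoromethanesulfonate
Conditions: KN(SiMe3)2, THF, −78 °C; PhNTf2, −78 to 0 °C
Reagents that add atoms: N-phenylbis(trifluoromethanesulfonimide), O=S(=O)(N(c1ccccc1)S(=O)(=O)C(F)(F)F)C(F)(F)F
Why: Kinetic deprotonation of the enone at its only α′ position, the acetyl methyl group, and O-sulfonylation of the cross-conjugated enolate with PhNTf2 (enol triflate formation) fix the new alkene between C11 and C12.

Step 8
Reactants: 12 dienyl triflate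
Product: 13 (4aS,8aS)-1-ethenyl-2,5,5,8a-tetramethyl-3,4,4a,5,6,7,8,8a-octahydronaphthalene
Conditions: Pd(OAc)2 (5 mol %), PPh3 (10 mol %), HCO2H, Et3N, DMF, 60 °C
Reagents that add atoms: none
Why: Palladium-catalysed formate reduction of an enol triflate: oxidative addition to zerovalent palladium, formate exchange, loss of CO2 and reductive elimination replace C11–O by C11–H without moving the tetrasubstituted alkene, which completes the deoxygenation of C11.

Step 9
Reactants: 14 ethyl (triphenylphosphoranylidene)acetate; 15 acrolein
Product: 17 ethyl (2Z)-2-iodopenta-2,4-dienoate, via iodo ylide 16 (not isolated)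
Conditions: NIS, CH2Cl2, −20 °C; then acrolein, −20 °C to rt
Reagents that add atoms: N-iodosuccinimide, O=C1CCC(=O)N1I
Why: Electrophilic iodination of the stabilised ylide gives the iodo ylide 16, whose Wittig olefination of acrolein should favour the isomer with the ester trans to the vinyl group, that is the Z-iodide, the minor isomer being removed by chromatography.

Step 10
Reactants: 17 ethyl (2Z)-2-iodopenta-2,4-dienoate
Product: 18 (2Z)-2-iodopenta-2,4-dien-1-ol
Conditions: i-Bu2AlH (2.2 equiv), CH2Cl2, −78 °C; aqueous work-up
Reagents that add atoms: none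
Why: Reduction of the α,β-unsaturated ester with two hydrides from i-Bu2AlH at low temperature gives the allylic alcohol by 1,2-addition and leaves the vinylic C–I bond and the alkene geometry untouched.

Step 11
Reactants: 13 vinyl decalin; 18 (2Z)-2-iodopenta-2,4-dien-1-ol
Product: 20 (2E)-2-{2-[(4aS,8aS)-2,5,5,8a-tetramethyl-3,4,4a,5,6,7,8,8a-octahydronaphthalen-1-yl]ethyl}penta-2,4-dien-1-ol, via B-alkyl-9-BBN 19 (not isolated)
Conditions: 9-BBN-H, THF, 0 °C to rt; then 18, PdCl2(dppf) (5 mol %), AsPh3 (5 mol %), Cs2CO3, DMF–H2O, rt
Reagents that add atoms: none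
Why: Hydroboration with the bulky 9-BBN-H takes place only at the monosubstituted vinyl group and puts boron on terminal C12, and the B-alkyl Suzuki–Miyaura coupling of 19 with the vinyl iodide forms C12–C13 with retention of alkene geometry, which turns the Z-iodide into the 13E allylic alcohol.

Step 12
Reactants: 20 terminal dienol; 21 4-bromofuran-2(5H)-one
Product: 22 4-{(1E,3E)-4-(hydroxymethyl)-6-[(4aS,8aS)-2,5,5,8a-tetramethyl-3,4,4a,5,6,7,8,8a-octahydronaphthalen-1-yl]hexa-1,3-dien-1-yl}furan-2(5H)-one (CNP0232848.5)
Conditions: Pd(OAc)2 (10 mol %), n-Bu4NCl, NaHCO3, DMF, 60 °C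
Reagents that add atoms: none
Why: Mizoroki–Heck vinylation: zerovalent palladium inserts into the C–Br bond of the β-bromo enoate 21, the vinylpalladium species adds to the unhindered terminal CH2 (C16) of the diene and syn β-hydride elimination gives the 15E alkene, while the trisubstituted C13=C14 and tetrasubstituted C8=C9 alkenes are too hindered to insert and the bicarbonate base spares the butenolide and the free alcohol.

Compound list
1 | (±)-α-ionone, (E)-4-(2,6,6-trimethylcyclohex-2-en-1-yl)but-3-en-2-one | CC(=O)/C=C/C1C(C)=CCCC1(C)C | starting material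
2 | (S)-(−)-α-ionone | CC(=O)/C=C/[C@@H]1C(C)=CCCC1(C)C | intermediate
3 | (S)-dihydro-α-ionone | CC(=O)CC[C@@H]1C(C)=CCCC1(C)C | intermediate
4 | (S)-dihydro-α-ionone ethylene ketal | CC1(CC[C@@H]2C(C)=CCCC2(C)C)OCCO1 | intermediate
5 | p-tolyl 2-(trimethylsilyl)ethynyl sulfone | Cc1ccc(cc1)S(=O)(=O)C#C[Si](C)(C)C | starting material
6 | (5S,10S) silyl alkyne ketal, alkynyl trans to the side chain | C[Si](C)(C)C#C[C@@]1(C)CCCC(C)(C)[C@@H]1CCC2(C)OCCO2 | intermediate
7 | lithium acetylide of the ketal | [Li]C#C[C@@]1(C)CCCC(C)(C)[C@@H]1CCC2(C)OCCO2 | intermediate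
8 | propynyl ketal | CC#C[C@@]1(C)CCCC(C)(C)[C@@H]1CCC2(C)OCCO2 | intermediate
9 | 4-[(1S,2S)-2,6,6-trimethyl-2-(prop-1-yn-1-yl)cyclohexyl]butan-2-one | CC#C[C@@]1(C)CCCC(C)(C)[C@@H]1CCC(C)=O | intermediate
10 | ring-fused oxetene (four-membered ring O–C8–C9=C11; C8 configuration immaterial, lost on opening) | CC1=C2[C@@]3(C)CCCC(C)(C)[C@@H]3CCC2(C)O1 | intermediate
11 | 1-[(4aS,8aS)-2,5,5,8a-tetramethyl-3,4,4a,5,6,7,8,8a-octahydronaphthalen-1-yl]ethan-1-one | CC1=C(C(C)=O)[C@@]2(C)CCCC(C)(C)[C@@H]2CC1 | intermediate
12 | C11 enol triflate | CC1=C(C(=C)OS(=O)(=O)C(F)(F)F)[C@@]2(C)CCCC(C)(C)[C@@H]2CC1 | intermediate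
13 | C9-vinyl decalin | CC1=C(C=C)[C@@]2(C)CCCC(C)(C)[C@@H]2CC1 | intermediate
14 | ethyl (triphenylphosphoranylidene)acetate | CCOC(=O)C=P(c1ccccc1)(c1ccccc1)c1ccccc1 | starting material
15 | acrolein | C=CC=O | starting material
16 | ethyl iodo(triphenylphosphoranylidene)acetate | CCOC(=O)C(I)=P(c1ccccc1)(c1ccccc1)c1ccccc1 | intermediate
17 | ethyl (2Z)-2-iodopenta-2,4-dienoate | I/C(=C\C=C)C(=O)OCC | intermediate
18 | (2Z)-2-iodopenta-2,4-dien-1-ol | I/C(=C\C=C)CO | intermediate
19 | C12 B-alkyl-9-borabicyclo[3.3.1]nonane | CC1=C(CCB2C3CCCC2CCC3)[C@@]2(C)CCCC(C)(C)[C@@H]2CC1 | intermediate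
20 | 13E terminal dienol | CC1=C(CC/C(=C\C=C)CO)[C@@]2(C)CCCC(C)(C)[C@@H]2CC1 | intermediate
21 | 4-bromofuran-2(5H)-one | BrC1=CC(=O)OC1 | starting material
22 | CNP0232848.5 | CC1=C(CC/C(=C\C=C\C2=CC(=O)OC2)CO)[C@@]2(C)CCCC(C)(C)[C@@H]2CC1 | target

Total step count: 12. Longest linear sequence: 10 (steps 1–8, 11 and 12).

Steps most likely to fail

**Step 4.**
- Risk: facial selectivity in the capture of the C10 radical may be poor. The hindered radical may also be reduced before it meets the sulfone.
- Fallback: polar and stereospecific, setting out from 4 and returning at 8.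
- Epoxidation of 4 (mCPBA, NaHCO3, CH2Cl2, 0 °C) and separation of the diastereomers gives the side-chain-face epoxy ketal F1.
- Lithium trimethyl(prop-1-ynyl)aluminate, LiAlMe3(C≡CMe), made from prop-1-ynyllithium and AlMe3, is combined with BF3·OEt2 at −78 °C. This reagent opens trisubstituted epoxides at the more substituted carbon with inversion.
- The propynyl group therefore arrives anti to the side chain and gives the C1-hydroxy propynyl ketal F2. The C10 configuration then follows from the separated epoxide rather than from a facial preference.
- NaH, CS2 and MeI convert F2 into the C1 S-methyl xanthate F3.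
- Barton–McCombie deoxygenation (Bu3SnH, AIBN, toluene, 80 °C) leads to 8, which aqueous HCl converts into 9 as in step 5.

**Step 6.**
- Risk: the activated alkyne may be diverted into enol (Conia-ene) cyclisation through C7, or into hydration. Reactivity may also be lacking because C9 is neopentyl.
- Fallback: keeps the C8–C9 disconnection but forms the bond reductively, setting out from 9 and returning at 11.
- A ketyl–alkyne 6-exo-dig radical cyclisation (SmI2, HMPA, t-BuOH, THF, rt) gives the ethylidene carbinol F4, a tertiary allylic alcohol at C8 with an exocyclic C9=C11 alkene.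
- Babler–Dauben oxidative transposition with pyridinium chlorochromate, [C5H5NH][CrO3Cl], in CH2Cl2 moves the oxygen from C8 to C11 and the alkene into C8=C9. This gives 11.

**Step 12.**
- Risk: C13=C14 geometry may be lost through equilibration of the π-allylpalladium species formed after insertion into the diene. The bromobutenolide may also degrade under base.
- Fallback: sets out from 20 and returns at 22.
- Cross metathesis of the terminal alkene with vinylboronic acid pinacol ester uses the second-generation Grubbs catalyst, RuCl2(=CHPh)(PCy3)(H2IMes), in CH2Cl2 at 40 °C. It gives the (E)-dienyl pinacol boronate F5.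
- Suzuki–Miyaura coupling of F5 with 21 (PdCl2(dppf), K3PO4, THF–H2O, rt) forms C16–C4′ with retention of both alkene geometries and gives 22.

Further compounds
F1 | step 4 | side-chain-face epoxy ketal (C1–C10 epoxide of 4, oxygen cis to the C5 side chain) | C[C@@]12O[C@@H]1CCC(C)(C)[C@@H]2CCC3(C)OCCO3
F2 | step 4 | C1-hydroxy propynyl ketal (propynyl trans, hydroxyl cis to the C5 side chain) | CC#C[C@@]1(C)[C@H](O)CCC(C)(C)[C@@H]1CCC2(C)OCCO2
F3 | step 4 | C1 S-methyl xanthate | CC#C[C@@]1(C)[C@H](OC(=S)SC)CCC(C)(C)[C@@H]1CCC2(C)OCCO2
F4 | step 6 | ethylidene carbinol (C8 epimers and alkene isomers converge on 11) | CC=C1[C@@]2(C)CCCC(C)(C)[C@@H]2CCC1(C)O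
F5 | step 12 | (E)-dienyl pinacol boronate | CC1=C(CC/C(=C\C=C\B2OC(C)(C)C(C)(C)O2)CO)[C@@]2(C)CCCC(C)(C)[C@@H]2CC1
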